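**Plan**
- Retrosynthesis: after removing four benzyl ethers and one O-methyl group, ring C (the dihydropyran) is opened across C4–C3 and O1–C2 in one retro-[4+2]. This gives an o-quinone methide of ring A and a 2-vinylphenol (future ring B). The C4 carbon is then removed (ortho-formylation), and the side chain is cut at the aryl–CH bond (conjugate addition) and at the enone C=C (aldol).
- Enabling feature: in ring A, O1 on C8a is ortho and the C7 oxygen is para to the C4 methylene, so a C4 benzylic alcohol ionises easily to the heterodiene C4=C4a–C8a=O1. C2 carries an aryl ring with an ortho oxygen, so C3–C2 can come from an electron-rich 2-vinylphenol whose OH also binds a chiral acid.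
- Forward order: chalcone, then rhodium-catalysed arylation, then deoxygenation to the 1,3-diarylpropyl chain on ring A, then CH2OH at the future C4, then the [4+2] that closes ring C and joins ring B, then O-methylation and debenzylation.
- Stereochemistry: the (R)-diarylmethine centre comes from the (S)-BINAP rhodium catalyst. The (2S)-centre comes from the chiral phosphoric acid in the cycloaddition; the two centres are remote, so each is set by its catalyst.
- Helpers: the free ortho-OH on the vinylphenol (methylated afterwards to the target's OMe), benzyl on O7, 4-methoxybenzyl on the future O1, and the benzylic-alcohol oxidation level at C4.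

Key step: step 11

Assumption: the benzyl-protected building blocks bought for steps 3, 5 and 10 are taken as purchasable, and the catalyst antipodes named in steps 5 and 11 are model-based predictions of the sense of induction; if a test reaction shows the opposite sense, the mirror-image catalyst is used and nothing else changes.

Notation: R* = (1R)-3-[4-(benzyloxy)-2-methoxyphenyl]-1-[4-(benzyloxy)phenyl]propyl; PMB = 4-methoxybenzyl.

**Step 1**
Reactants: 1 2,4-dihydroxybenzaldehyde
Product: 2 2-hydroxy-4-(PMB-oxy)benzaldehyde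
Conditions: PMBCl (1.05 equiv), NaHCO3, KI (cat.), MeCN, 70 °C
Reagents that add atoms: 4-methoxybenzyl chloride, COc1ccc(CCl)cc1
Why: The 4-OH is the more acidic, unhindered phenol while the 2-OH is locked in a hydrogen bond to the formyl group, so a weak base should give regioselective Williamson etherification at O4.

**Step 2**
Reactants: 2 2-hydroxy-4-(PMB-oxy)benzaldehyde
Product: 3 2-(benzyloxy)-4-(PMB-oxy)benzaldehyde
Conditions: BnBr, K2CO3, DMF, 60 °C
Reagents that add atoms: benzyl bromide, BrCc1ccccc1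
Why: Williamson etherification of the remaining chelated phenol under more forcing conditions installs the benzyl ether that protects the future C7 oxygen to the end.

**Step 3**
Reactants: 4 1-[4-(benzyloxy)-2-hydroxyphenyl]ethanone
Product: 5 1-[4-(benzyloxy)-2-methoxyphenyl]ethanone
Conditions: MeI, K2CO3, DMF, 50 °C
Reagents that add atoms: iodomethane, CI
Why: Williamson O-methylation of the chelated phenol provides the methoxy group of the 4-hydroxy-2-methoxyphenyl ring.

**Step 4**
Reactants: 3 2-(benzyloxy)-4-(PMB-oxy)benzaldehyde; 5 1-[4-(benzyloxy)-2-methoxyphenyl]ethanone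
Product: 6 (E)-3-[2-(benzyloxy)-4-(PMB-oxy)phenyl]-1-[4-(benzyloxy)-2-methoxyphenyl]prop-2-en-1-one
Conditions: KOH (aq.), EtOH/THF, rt
Reagents that add atoms: none
Why: Claisen–Schmidt (crossed aldol) condensation of the non-enolisable aldehyde with the methyl ketone should give the thermodynamically favoured (E)-enone, all ether groups being base-stable.

**Step 5**
Reactants: 6 (E)-enone; 7 4-(benzyloxy)phenylboronic acid
Product: 8 (3R)-3-[2-(benzyloxy)-4-(PMB-oxy)phenyl]-1-[4-(benzyloxy)-2-methoxyphenyl]-3-[4-(benzyloxy)phenyl]propan-1-one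
Conditions: [Rh(OH)((S)-BINAP)]2 (1.5 mol%), 7 (2.5 equiv), dioxane/H2O 10:1, 50 °C
Reagents that add atoms: none
Why: Rhodium-catalysed asymmetric conjugate addition of an arylboronic acid (Hayashi–Miyaura reaction), in which the aryl–rhodium species bound to (S)-BINAP is expected to insert the (E)-enone from its α-Si/β-Si face, which corresponds to the (R)-configured diarylmethine centre, before hydrolysis of the oxa-π-allyl rhodium intermediate releases the ketone.

**Step 6**
Reactants: 8 (3R)-ketone
Product: 9 (3R)-3-[2-(benzyloxy)-4-(PMB-oxy)phenyl]-1-[4-(benzyloxy)-2-methoxyphenyl]-3-[4-(benzyloxy)phenyl]propan-1-ol (both C1 epimers)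
Conditions: NaBH4, THF/MeOH, 0 °C to rt
Reagents that add atoms: none
Why: Borohydride reduction of the ketone gives the benzylic alcohol, whose uncontrolled carbinol centre is removed in the next step.

**Step 7**
Reactants: 9 (3R)-alcohol
Product: 10 3-(benzyloxy)-4-R*-phenol
Conditions: Et3SiH (5 equiv), TFA (10% v/v), CH2Cl2, −10 to 0 °C, short reaction time
Reagents that add atoms: none
Why: Ionic hydrogenation, in which TFA ionises the alcohol to a cation stabilised by the ortho-methoxy and para-benzyloxy groups and Et3SiH reduces it to CH2, while the same acid cleaves the aryl PMB ether (its cation is scavenged by the silane) and the plain benzyl ethers and the non-adjacent stereocentre should survive.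

**Step 8**
Reactants: 10 3-(benzyloxy)-4-R*-phenol
Product: 11 4-(benzyloxy)-2-hydroxy-5-R*-benzaldehyde
Conditions: MgCl2, Et3N, (CH2O)n, THF, reflux; dilute HCl work-up
Reagents that add atoms: paraformaldehyde (as formaldehyde), C=O
Why: Magnesium-mediated ortho-formylation (Casnati–Skattebøl type), in which the magnesium phenoxide delivers formaldehyde only to an ortho carbon and the site between the two oxygens is shielded by the benzyloxy group, so the formyl group should enter at the open ortho position after hydride transfer from the benzylic alkoxide to a second formaldehyde.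

**Step 9**
Reactants: 11 4-(benzyloxy)-2-hydroxy-5-R*-benzaldehyde
Product: 12 5-(benzyloxy)-2-(hydroxymethyl)-4-R*-phenol
Conditions: NaBH4, THF/MeOH, 0 °C; neutral work-up, used crude
Reagents that add atoms: none
Why: Borohydride reduction of the aldehyde gives the 2-hydroxybenzyl alcohol, the latent o-quinone methide, which is kept away from acid until the next step.

**Step 10**
Reactants: 13 5-(benzyloxy)-2-hydroxybenzaldehyde
Product: 14 4-(benzyloxy)-2-vinylphenol
Conditions: Ph3PCH3Br (2.5 equiv), KOtBu (2.4 equiv), THF, 0 °C to rt; stored cold, used promptly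
Reagents that add atoms: methyltriphenylphosphonium bromide, C[P+](c1ccccc1)(c1ccccc1)c1ccccc1.[Br-]
Why: Wittig methylenation with excess non-stabilised ylide (one equivalent of base is taken by the phenol) converts the salicylaldehyde into the 2-vinylphenol.

**Step 11**
Reactants: 12 5-(benzyloxy)-2-(hydroxymethyl)-4-R*-phenol; 14 4-(benzyloxy)-2-vinylphenol
Product: 16 (2S)-7-(benzyloxy)-2-[5-(benzyloxy)-2-hydroxyphenyl]-6-R*-chroman, via o-quinone methide 15 (not isolated)
Conditions: (R)-TRIP [(R)-3,3'-bis(2,4,6-triisopropylphenyl)-1,1'-binaphthyl-2,2'-diyl hydrogen phosphate] (10 mol%), 14 (2 equiv, added slowly), 3 Å molecular sieves, toluene, 0 °C to rt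
Reagents that add atoms: none
Why: The phosphoric acid protonates the benzylic hydroxyl of 12 and water is lost, helped by the para-benzyloxy and ortho-hydroxy lone pairs, to give o-quinone methide 15 held through its carbonyl oxygen on the P–OH site while the phenolic OH of 14 binds the P=O oxygen; in this complex the terminal vinyl carbon of 14 attacks the exocyclic methylene of 15 (C4–C3 bond) and the quinone-methide oxygen closes on the benzylic carbon (O1–C2 bond). The closest known reaction type is the chiral-phosphoric-acid-catalysed inverse-electron-demand oxa-Diels–Alder reaction of o-quinone methides from o-hydroxybenzyl alcohols with 2-vinylphenols. Ring C closes by a [4+2] cycloaddition that is concerted but highly asynchronous (at the stepwise limit, a Michael addition followed by 6-exo-trig oxa-Michael closure onto the vinylphenol-derived quinone methide). The C2 stereocentre is set by the chiral pocket of the acid, since the existing (R)-centre lies on the far side of ring A and is not touched. Regioselectivity (2-aryl, not 3-aryl) follows from the polarisation of both partners, and chemoselectivity is secured by the substrate: only one free OH is ortho to the CH2OH group, the ring position para to that OH is blocked by R* so self-condensation is suppressed, and the ortho-OH makes 14 a far better π-nucleophile than the benzyloxy arenes of 12.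

**Step 12**
Reactants: 16 (2S)-7-(benzyloxy)-2-[5-(benzyloxy)-2-hydroxyphenyl]-6-R*-chroman
Product: 17 (2S)-7-(benzyloxy)-2-[5-(benzyloxy)-2-methoxyphenyl]-6-R*-chroman
Conditions: MeI, K2CO3, DMF, 0 °C to rt
Reagents that add atoms: iodomethane, CI
Why: Williamson O-methylation of the only free phenol turns the directing ortho-hydroxyl into the 2-methoxy group of the target, under mild base at low temperature so that retro-oxa-Michael opening of the chroman should not compete.

**Step 13**
Reactants: 17 (2S)-7-(benzyloxy)-2-[5-(benzyloxy)-2-methoxyphenyl]-6-R*-chroman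
Product: 18 (2S)-2-(5-hydroxy-2-methoxyphenyl)-6-[(1R)-3-(4-hydroxy-2-methoxyphenyl)-1-(4-hydroxyphenyl)propyl]chroman-7-ol (CNP0239474.1)
Conditions: H2 (1 atm), 10% Pd/C, EtOAc/MeOH, rt
Reagents that add atoms: none
Why: Hydrogenolysis of the four benzyl ethers over palladium on carbon under neutral conditions should leave the cyclic benzylic C2–O1 bond and both stereocentres intact.

**Compound list**
1 | 2,4-dihydroxybenzaldehyde | O=Cc1ccc(O)cc1O | starting material
2 | 2-hydroxy-4-[(4-methoxybenzyl)oxy]benzaldehyde | O=Cc1ccc(OCc2ccc(OC)cc2)cc1O | intermediate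
3 | 2-(benzyloxy)-4-[(4-methoxybenzyl)oxy]benzaldehyde | O=Cc1ccc(OCc2ccc(OC)cc2)cc1OCc1ccccc1 | intermediate
4 | 1-[4-(benzyloxy)-2-hydroxyphenyl]ethanone | CC(=O)c1ccc(OCc2ccccc2)cc1O | starting material
5 | 1-[4-(benzyloxy)-2-methoxyphenyl]ethanone | CC(=O)c1ccc(OCc2ccccc2)cc1OC | intermediate
6 | (E)-3-[2-(benzyloxy)-4-[(4-methoxybenzyl)oxy]phenyl]-1-[4-(benzyloxy)-2-methoxyphenyl]prop-2-en-1-one | COc1cc(OCc2ccccc2)ccc1C(=O)/C=C/c1ccc(OCc2ccc(OC)cc2)cc1OCc1ccccc1 | intermediate
7 | 4-(benzyloxy)phenylboronic acid | OB(O)c1ccc(OCc2ccccc2)cc1 | starting material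
8 | (3R)-3-[2-(benzyloxy)-4-[(4-methoxybenzyl)oxy]phenyl]-1-[4-(benzyloxy)-2-methoxyphenyl]-3-[4-(benzyloxy)phenyl]propan-1-one | COc1cc(OCc2ccccc2)ccc1C(=O)C[C@H](c1ccc(OCc2ccccc2)cc1)c1ccc(OCc2ccc(OC)cc2)cc1OCc1ccccc1 | intermediate
9 | (3R)-3-[2-(benzyloxy)-4-[(4-methoxybenzyl)oxy]phenyl]-1-[4-(benzyloxy)-2-methoxyphenyl]-3-[4-(benzyloxy)phenyl]propan-1-ol, C1 epimers | COc1cc(OCc2ccccc2)ccc1C(O)C[C@H](c1ccc(OCc2ccccc2)cc1)c1ccc(OCc2ccc(OC)cc2)cc1OCc1ccccc1 | intermediate
10 | 3-(benzyloxy)-4-[(1R)-3-[4-(benzyloxy)-2-methoxyphenyl]-1-[4-(benzyloxy)phenyl]propyl]phenol | COc1cc(OCc2ccccc2)ccc1CC[C@H](c1ccc(OCc2ccccc2)cc1)c1ccc(O)cc1OCc1ccccc1 | intermediate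
11 | 4-(benzyloxy)-5-[(1R)-3-[4-(benzyloxy)-2-methoxyphenyl]-1-[4-(benzyloxy)phenyl]propyl]-2-hydroxybenzaldehyde | COc1cc(OCc2ccccc2)ccc1CC[C@H](c1ccc(OCc2ccccc2)cc1)c1cc(C=O)c(O)cc1OCc1ccccc1 | intermediate
12 | 5-(benzyloxy)-4-[(1R)-3-[4-(benzyloxy)-2-methoxyphenyl]-1-[4-(benzyloxy)phenyl]propyl]-2-(hydroxymethyl)phenol | COc1cc(OCc2ccccc2)ccc1CC[C@H](c1ccc(OCc2ccccc2)cc1)c1cc(CO)c(O)cc1OCc1ccccc1 | intermediate
13 | 5-(benzyloxy)-2-hydroxybenzaldehyde | O=Cc1cc(OCc2ccccc2)ccc1O | starting material
14 | 4-(benzyloxy)-2-vinylphenol | C=Cc1cc(OCc2ccccc2)ccc1O | intermediate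
15 | 3-(benzyloxy)-4-[(1R)-3-[4-(benzyloxy)-2-methoxyphenyl]-1-[4-(benzyloxy)phenyl]propyl]-6-methylidenecyclohexa-2,4-dien-1-one (o-quinone methide, not isolated) | COc1cc(OCc2ccccc2)ccc1CC[C@H](c1ccc(OCc2ccccc2)cc1)C1=CC(=C)C(=O)C=C1OCc1ccccc1 | intermediate
16 | 4-(benzyloxy)-2-[(2S)-7-(benzyloxy)-6-[(1R)-3-[4-(benzyloxy)-2-methoxyphenyl]-1-[4-(benzyloxy)phenyl]propyl]chroman-2-yl]phenol | COc1cc(OCc2ccccc2)ccc1CC[C@H](c1ccc(OCc2ccccc2)cc1)c1cc2c(cc1OCc1ccccc1)O[C@H](c1cc(OCc3ccccc3)ccc1O)CC2 | intermediate
17 | (2S)-7-(benzyloxy)-2-[5-(benzyloxy)-2-methoxyphenyl]-6-[(1R)-3-[4-(benzyloxy)-2-methoxyphenyl]-1-[4-(benzyloxy)phenyl]propyl]chroman | COc1cc(OCc2ccccc2)ccc1CC[C@H](c1ccc(OCc2ccccc2)cc1)c1cc2c(cc1OCc1ccccc1)O[C@H](c1cc(OCc3ccccc3)ccc1OC)CC2 | intermediate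
18 | (2S)-2-(5-hydroxy-2-methoxyphenyl)-6-[(1R)-3-(4-hydroxy-2-methoxyphenyl)-1-(4-hydroxyphenyl)propyl]chroman-7-ol | COc1cc(O)ccc1CC[C@H](c1ccc(O)cc1)c1cc2c(cc1O)O[C@H](c1cc(O)ccc1OC)CC2 | target

**Step count and risks**
Total step count: 13. Longest linear sequence: 11 steps (steps 1, 2, 4, 5, 6, 7, 8, 9, 11, 12, 13).

Steps most likely to fail:

1. Step 11. The quinone methide may be consumed by self-condensation, the vinylphenol may oligomerise under acid, or facial discrimination at C2 may be insufficient, leaving a C2 epimer that is hard to separate because the two centres are remote. The fallback sets out from 11 and comes back at 17, replacing steps 9 to 12. Commercial 1-[5-(benzyloxy)-2-hydroxyphenyl]ethanone is O-methylated (MeI, K2CO3) to 1-[5-(benzyloxy)-2-methoxyphenyl]ethanone F1. Claisen–Schmidt condensation of 11 with F1 (KOH, EtOH) should give the (E)-2-hydroxychalcone F2. Hydrogenation of its C=C bond with RhCl(PPh3)3/H2, which leaves benzyl ethers alone, should give the dihydrochalcone F3. Corey–Bakshi–Shibata reduction with (S)-Me-CBS and BH3·SMe2 should give the (R)-benzylic alcohol F4. Mitsunobu cyclisation (PPh3, DIAD, THF, 0 °C) then forms O1–C2 with inversion and should give 17 with the (2S) configuration.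

2. Step 7. The benzylic cation may be captured by the neighbouring benzyloxy oxygen (cyclisation with loss of benzyl) or by an arene, the freed phenol may be re-alkylated by the PMB cation, and benzyl ethers may be partly lost. The fallback sets out from 8 and comes back at 10, replacing steps 6 and 7, and avoids any carbocation at the chain. Condensation of 8 with TsNHNH2 (EtOH, cat. AcOH) should give the tosylhydrazone F5. Reduction with catecholborane followed by NaOAc·3H2O (hydride addition to C=N, then loss of sulfinate and N2) should give the PMB-protected diarylpropane F6. The PMB ether alone is then removed by brief exposure to 5% TFA and Et3SiH in CH2Cl2 at 0 °C to give 10.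

3. Step 5. Insertion of the hindered ortho-benzyloxy enone may be slow, so that protodeboronation wins, and the facial selectivity is a prediction. The fallback sets out from 2 and comes back at 8, replacing steps 2, 4 and 5; it uses a temporary lactone ring as the acceptor. Wittig olefination and lactonisation of 2 with Ph3P=CHCO2Et in hot N,N-diethylaniline should give 7-(PMB-oxy)coumarin F7. Addition of 7 under Rh(acac)(C2H4)2/(R)-SEGPHOS catalysis (dioxane/H2O, 60 °C) should give the (4R)-4-aryl-dihydrocoumarin F8; this planar acceptor has no ortho hindrance, and the (R)-ligand should deliver the aryl group to the α-Re face, which for the Z-locked enoate is again the (R)-centre. Benzylation of commercial 4-bromo-3-methoxyphenol gives 4-(benzyloxy)-1-bromo-2-methoxybenzene F9; its aryllithium (nBuLi, THF, −78 °C) opens lactone F8 to the phenolic ketone F10. Benzylation of F10 (BnBr, K2CO3, DMF) gives 8.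

**Further compounds**
F1 | step 11 | 1-[5-(benzyloxy)-2-methoxyphenyl]ethanone | CC(=O)c1cc(OCc2ccccc2)ccc1OC
F2 | step 11 | (E)-3-[4-(benzyloxy)-5-[(1R)-3-[4-(benzyloxy)-2-methoxyphenyl]-1-[4-(benzyloxy)phenyl]propyl]-2-hydroxyphenyl]-1-[5-(benzyloxy)-2-methoxyphenyl]prop-2-en-1-one | COc1cc(OCc2ccccc2)ccc1CC[C@H](c1ccc(OCc2ccccc2)cc1)c1cc(/C=C/C(=O)c2cc(OCc3ccccc3)ccc2OC)c(O)cc1OCc1ccccc1
F3 | step 11 | 3-[4-(benzyloxy)-5-[(1R)-3-[4-(benzyloxy)-2-methoxyphenyl]-1-[4-(benzyloxy)phenyl]propyl]-2-hydroxyphenyl]-1-[5-(benzyloxy)-2-methoxyphenyl]propan-1-one | COc1cc(OCc2ccccc2)ccc1CC[C@H](c1ccc(OCc2ccccc2)cc1)c1cc(CCC(=O)c2cc(OCc3ccccc3)ccc2OC)c(O)cc1OCc1ccccc1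
F4 | step 11 | 5-(benzyloxy)-2-[(3R)-3-[5-(benzyloxy)-2-methoxyphenyl]-3-hydroxypropyl]-4-[(1R)-3-[4-(benzyloxy)-2-methoxyphenyl]-1-[4-(benzyloxy)phenyl]propyl]phenol | COc1cc(OCc2ccccc2)ccc1CC[C@H](c1ccc(OCc2ccccc2)cc1)c1cc(CC[C@@H](O)c2cc(OCc3ccccc3)ccc2OC)c(O)cc1OCc1ccccc1
F5 | step 7 | tosylhydrazone of ketone 8 | COc1cc(OCc2ccccc2)ccc1C(=NNS(=O)(=O)c1ccc(C)cc1)C[C@H](c1ccc(OCc2ccccc2)cc1)c1ccc(OCc2ccc(OC)cc2)cc1OCc1ccccc1
F6 | step 7 | 2-(benzyloxy)-1-[(1R)-3-[4-(benzyloxy)-2-methoxyphenyl]-1-[4-(benzyloxy)phenyl]propyl]-4-[(4-methoxybenzyl)oxy]benzene | COc1cc(OCc2ccccc2)ccc1CC[C@H](c1ccc(OCc2ccccc2)cc1)c1ccc(OCc2ccc(OC)cc2)cc1OCc1ccccc1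
F7 | step 5 | 7-[(4-methoxybenzyl)oxy]-2H-chromen-2-one | O=C1C=Cc2ccc(OCc3ccc(OC)cc3)cc2O1
F8 | step 5 | (4R)-4-[4-(benzyloxy)phenyl]-7-[(4-methoxybenzyl)oxy]chroman-2-one | O=C1C[C@H](c2ccc(OCc3ccccc3)cc2)c2ccc(OCc3ccc(OC)cc3)cc2O1
F9 | step 5 | 4-(benzyloxy)-1-bromo-2-methoxybenzene | COc1cc(OCc2ccccc2)ccc1Br
F10 | step 5 | (3R)-1-[4-(benzyloxy)-2-methoxyphenyl]-3-[4-(benzyloxy)phenyl]-3-[2-hydroxy-4-[(4-methoxybenzyl)oxy]phenyl]propan-1-one | COc1cc(OCc2ccccc2)ccc1C(=O)C[C@H](c1ccc(OCc2ccccc2)cc1)c1ccc(OCc2ccc(OC)cc2)cc1O
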